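**Plan**

- Retrosynthesis: the C9(spiro)–C9a(aryl) bond is cut first, giving the open-chain phenolic 1,4-diarylbutyl benzoate 19. Then, in order: the benzoate and silyl groups, the C7 methyl centre (back to an exo-methylene, 16), the C=CH2 and ArCH2–C(O) bonds (Weinreb amide 11 + benzylic Grignard from 4), and the C5–C6 aldol bond (5 + 6).
- Forward: aldol → Weinreb amide → benzyl ketone → 1,1-disubstituted alkene → hydrogenation builds the chain. The seven-membered carbocycle and the cross-conjugated dienone arise together in the last step.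
- Enabling feature: the 3,5-dimethoxy-4-oxocyclohexa-2,5-diene ring is the two-electron-oxidised form of a syringyl phenol whose para carbon is the spiro atom C9. Through the four-carbon chain it sits in a 1,7-relationship to a free ortho CH (C9a) of the 1,2,3-trimethoxybenzene ring, which is ortho and para to methoxy groups.
- Stereochemistry: C5 and C6 come from an Evans syn-aldol with the (R)-benzyloxazolidinone; C7 comes from hydroxyl-directed hydrogenation. C9 is not stereogenic because the dienone has two identical arms.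
- Remark: the stereocentres of the SMILES are read as 5R,6S,7R (benzo[7]annulene numbering), i.e. 5,6-trans and 6,7-trans on the ring, all-syn in the open chain.

Key step: step 13

**Route**

Step 1
Reactants: 1 syringaldehyde (4-hydroxy-3,5-dimethoxybenzaldehyde)
Product: 2 3,5-dimethoxy-4-(triisopropylsilyloxy)benzaldehyde
Conditions: TIPSCl, imidazole, DMF, rt
Reagents that add atoms: chlorotriisopropylsilane, CC(C)[Si](Cl)(C(C)C)C(C)C
Why: Imidazole-promoted silylation of the phenol; the aryl TIPS ether should survive Grignard formation, titanium methylenation, mild acid and hydrogenation and is later removable with fluoride beside a benzoate.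

Step 2
Reactants: 2 3,5-dimethoxy-4-(triisopropylsilyloxy)benzaldehyde
Product: 3 [3,5-dimethoxy-4-(triisopropylsilyloxy)phenyl]methanol
Conditions: NaBH4, MeOH, 0 °C
Reagents that add atoms: none
Why: Borohydride reduction of the aryl aldehyde to the benzylic alcohol, to which the aryl silyl ether is inert.

Step 3
Reactants: 3 [3,5-dimethoxy-4-(triisopropylsilyloxy)phenyl]methanol
Product: 4 5-(chloromethyl)-1,3-dimethoxy-2-(triisopropylsilyloxy)benzene
Conditions: PPh3, NCS, THF, 0 °C → rt
Reagents that add atoms: N-chlorosuccinimide, O=C1CCC(=O)N1Cl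
Why: Appel-type chlorination through an alkoxyphosphonium salt under neutral conditions, which spares the electron-rich benzylic system and the silyl ether.

Step 4
Reactants: 5 (R)-4-benzyl-3-propionyloxazolidin-2-one; 6 3,4,5-trimethoxybenzaldehyde
Product: 9 (R)-4-benzyl-3-[(2R,3R)-3-hydroxy-2-methyl-3-(3,4,5-trimethoxyphenyl)propanoyl]oxazolidin-2-one, via dibutylboron Z-enolate 7 (not isolated), via dibutylboron aldolate 8 (not isolated)
Conditions: Bu2BOTf, iPr2NEt, CH2Cl2, 0 °C; then 6, −78 → 0 °C; pH 7 buffer, MeOH, 30% H2O2, 0 °C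
Reagents that add atoms: none
Why: Evans syn-aldol reaction: the Z-boron enolate reacts through a Zimmerman–Traxler chair on the face away from the benzyl group of the (R)-auxiliary, which should set the carbinol centre (R) and the methyl centre (R here, S in the target only through a change of CIP priorities) as the syn pair.

Step 5
Reactants: 9 (R)-4-benzyl-3-[(2R,3R)-3-hydroxy-2-methyl-3-(3,4,5-trimethoxyphenyl)propanoyl]oxazolidin-2-one
Product: 10 (2R,3R)-3-hydroxy-N-methoxy-N,2-dimethyl-3-(3,4,5-trimethoxyphenyl)propanamide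
Conditions: MeNHOMe·HCl, AlMe3, CH2Cl2, −10 → 0 °C; aqueous work-up
Reagents that add atoms: N,O-dimethylhydroxylamine hydrochloride, CNOC.Cl
Why: Aluminium-amide transamidation to the Weinreb amide, directed to the exocyclic carbonyl by the aluminium alkoxide of the free β-hydroxyl, without epimerisation of the α-centre.

Step 6
Reactants: 10 (2R,3R)-3-hydroxy-N-methoxy-N,2-dimethyl-3-(3,4,5-trimethoxyphenyl)propanamide
Product: 11 (2R,3R)-N-methoxy-N,2-dimethyl-3-(triethylsilyloxy)-3-(3,4,5-trimethoxyphenyl)propanamide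
Conditions: TESCl, imidazole, CH2Cl2, 0 °C → rt
Reagents that add atoms: chlorotriethylsilane, CC[Si](Cl)(CC)CC
Why: Silylation of the secondary alcohol so that no alkoxide is present in the organometallic and methylenation steps (no retro-aldol or β-elimination); TES can later be removed by mild acid beside the aryl TIPS ether.

Step 7
Reactants: 4 5-(chloromethyl)-1,3-dimethoxy-2-(triisopropylsilyloxy)benzene; 11 (2R,3R)-N-methoxy-N,2-dimethyl-3-(triethylsilyloxy)-3-(3,4,5-trimethoxyphenyl)propanamide
Product: 14 (3R,4R)-1-[3,5-dimethoxy-4-(triisopropylsilyloxy)phenyl]-3-methyl-4-(triethylsilyloxy)-4-(3,4,5-trimethoxyphenyl)butan-2-one, via benzylic Grignard reagent 12 (not isolated), via chelated tetrahedral adduct 13 (not isolated)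
Conditions: 4, Mg turnings, THF, 0 °C; then 11, THF, 0 °C; sat. aq. NH4Cl
Reagents that add atoms: none
Why: Weinreb ketone synthesis: the N-methoxy magnesium chelate holds the tetrahedral adduct until the quench, so a single benzyl group should be transferred and the α-stereocentre is not enolised.

Step 8
Reactants: 14 (3R,4R)-1-[3,5-dimethoxy-4-(triisopropylsilyloxy)phenyl]-3-methyl-4-(triethylsilyloxy)-4-(3,4,5-trimethoxyphenyl)butan-2-one
Product: 15 (1R,2S)-3-[3,5-dimethoxy-4-(triisopropylsilyloxy)benzyl]-2-methyl-1-(3,4,5-trimethoxyphenyl)but-3-en-1-yl triethylsilyl ether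
Conditions: Cp2TiMe2, toluene/THF, 65 °C, dark
Reagents that add atoms: dimethyltitanocene, C[Ti](C)(C1C=CC=C1)C1C=CC=C1
Why: Petasis methylenation with a non-basic titanium carbene should convert the hindered, doubly enolisable benzyl ketone into the 1,1-disubstituted alkene without α-epimerisation or β-elimination of the silyloxy group.

Step 9
Reactants: 15 (1R,2S)-3-[3,5-dimethoxy-4-(triisopropylsilyloxy)benzyl]-2-methyl-1-(3,4,5-trimethoxyphenyl)but-3-en-1-yl triethylsilyl ether
Product: 16 (1R,2S)-3-[3,5-dimethoxy-4-(triisopropylsilyloxy)benzyl]-2-methyl-1-(3,4,5-trimethoxyphenyl)but-3-en-1-ol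
Conditions: PPTS (cat.), MeOH/CH2Cl2, 0 °C → rt
Reagents that add atoms: none
Why: Mild acid-catalysed methanolysis of the alkyl triethylsilyl ether, to which the aryl TIPS ether and the isolated alkene should be stable, frees the hydroxyl needed as directing group.

Step 10
Reactants: 16 (1R,2S)-3-[3,5-dimethoxy-4-(triisopropylsilyloxy)benzyl]-2-methyl-1-(3,4,5-trimethoxyphenyl)but-3-en-1-ol
Product: 17 (1R,2S,3R)-4-[3,5-dimethoxy-4-(triisopropylsilyloxy)phenyl]-2,3-dimethyl-1-(3,4,5-trimethoxyphenyl)butan-1-ol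
Conditions: [Rh(nbd)(dppb)]BF4 (5–10 mol %), H2 (50 bar), CH2Cl2, rt
Reagents that add atoms: none
Why: Hydroxyl-directed homogeneous hydrogenation of a homoallylic alcohol: in the Rh chelate the C-1 aryl group lies anti to C-3 and the C-2 methyl turns toward the =CH2 terminus to avoid A(1,2) strain with the arylmethyl group, so hydrogen should be delivered to the alkene face syn to the carbinol and C-3 is formed R, syn to both the C-2 methyl and the C-1 oxygen.

Step 11
Reactants: 17 (1R,2S,3R)-4-[3,5-dimethoxy-4-(triisopropylsilyloxy)phenyl]-2,3-dimethyl-1-(3,4,5-trimethoxyphenyl)butan-1-ol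
Product: 18 (1R,2S,3R)-4-[3,5-dimethoxy-4-(triisopropylsilyloxy)phenyl]-2,3-dimethyl-1-(3,4,5-trimethoxyphenyl)butyl benzoate
Conditions: BzCl, pyridine, DMAP (cat.), CH2Cl2, 0 °C → rt
Reagents that add atoms: benzoyl chloride, O=C(Cl)c1ccccc1
Why: DMAP-catalysed acylation that leaves the C–O bond and hence the carbinol configuration untouched; the ester is the target's substituent and also masks the oxygen for the oxidation.

Step 12
Reactants: 18 (1R,2S,3R)-4-[3,5-dimethoxy-4-(triisopropylsilyloxy)phenyl]-2,3-dimethyl-1-(3,4,5-trimethoxyphenyl)butyl benzoate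
Product: 19 (1R,2S,3R)-4-(4-hydroxy-3,5-dimethoxyphenyl)-2,3-dimethyl-1-(3,4,5-trimethoxyphenyl)butyl benzoate
Conditions: TBAF, AcOH, THF, 0 °C
Reagents that add atoms: none
Why: Fluoride cleavage of the aryl silyl ether driven by Si–F bond formation, buffered with acetic acid so that the phenoxide does not attack the benzoate.

Step 13
Reactants: 19 (1R,2S,3R)-4-(4-hydroxy-3,5-dimethoxyphenyl)-2,3-dimethyl-1-(3,4,5-trimethoxyphenyl)butyl benzoate
Product: 21 (5R,6S,7R)-1,2,3,3',5'-pentamethoxy-6,7-dimethyl-4'-oxo-5,6,7,8-tetrahydrospiro[benzo[7]annulene-9,1'-cyclohexa[2,5]dien]-5-yl benzoate, via aryloxy-λ3-iodane 20 (not isolated)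
Conditions: PhI(OCOCF3)2, CF3CH2OH, −40 °C; aq. NaHCO3
Reagents that add atoms: none
Why: The phenol oxygen displaces a trifluoroacetate on iodine(III) (iodane 20); loss of iodobenzene in the ionising, weakly nucleophilic fluoroalcohol leaves a phenoxenium ion stabilised by the two ortho methoxy groups, whose para carbon is attacked by the free ortho carbon of the trimethoxyphenyl ring (ortho to one OMe, para to another), and loss of the arenium proton gives the dienone. The closest known reaction type is the hypervalent-iodine oxidative phenol–arene coupling of para-substituted phenols to spirocyclohexadienones, known for seven-membered rings and for phenolic 1,4-diarylbutane lignans. The one ring closed is the seven-membered carbocycle, in a 7-exo-trig mode at the cationic para carbon (an ortho Friedel–Crafts closure, the arene π bond lying inside the new ring). No new stereocentre arises because the spiro carbon carries two identical CH=C(OMe) arms; the three existing centres are untouched and can all sit pseudo-equatorial in the closing chain. The step needs C–C closure at the para carbon in preference to solvent capture, loss of a benzylic proton to a p-quinone methide (which would close a six-membered aryltetralin) and later dienone–phenol rearrangement; this is secured by the benzoate on the C-5 oxygen (a free hydroxyl would close a six-membered spiro-ether), the two equivalent ortho positions of the symmetrical trimethoxyphenyl ring, the methoxy-blocked ortho positions of the phenol, and the cold, non-basic medium with bicarbonate quench.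

**Compound list**

1 | syringaldehyde (4-hydroxy-3,5-dimethoxybenzaldehyde) | COc1cc(C=O)cc(OC)c1O | starting material
2 | 3,5-dimethoxy-4-(triisopropylsilyloxy)benzaldehyde | COc1cc(C=O)cc(OC)c1O[Si](C(C)C)(C(C)C)C(C)C | intermediate
3 | [3,5-dimethoxy-4-(triisopropylsilyloxy)phenyl]methanol | COc1cc(CO)cc(OC)c1O[Si](C(C)C)(C(C)C)C(C)C | intermediate
4 | 5-(chloromethyl)-1,3-dimethoxy-2-(triisopropylsilyloxy)benzene | COc1cc(CCl)cc(OC)c1O[Si](C(C)C)(C(C)C)C(C)C | intermediate
5 | (R)-4-benzyl-3-propionyloxazolidin-2-one | CCC(=O)N1[C@H](Cc2ccccc2)COC1=O | starting material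
6 | 3,4,5-trimethoxybenzaldehyde | COc1cc(C=O)cc(OC)c1OC | starting material
7 | dibutylboron (Z)-enolate of 5 | C/C=C(\OB(CCCC)CCCC)N1[C@H](Cc2ccccc2)COC1=O | intermediate (not isolated)
8 | O-dibutylboryl aldolate of 9 | O=C1OC[C@@H](Cc2ccccc2)N1C(=O)[C@H](C)[C@@H](OB(CCCC)CCCC)c1cc(OC)c(OC)c(OC)c1 | intermediate (not isolated)
9 | (R)-4-benzyl-3-[(2R,3R)-3-hydroxy-2-methyl-3-(3,4,5-trimethoxyphenyl)propanoyl]oxazolidin-2-one | O=C1OC[C@@H](Cc2ccccc2)N1C(=O)[C@H](C)[C@@H](O)c1cc(OC)c(OC)c(OC)c1 | intermediate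
10 | (2R,3R)-3-hydroxy-N-methoxy-N,2-dimethyl-3-(3,4,5-trimethoxyphenyl)propanamide | CON(C)C(=O)[C@H](C)[C@@H](O)c1cc(OC)c(OC)c(OC)c1 | intermediate
11 | (2R,3R)-N-methoxy-N,2-dimethyl-3-(triethylsilyloxy)-3-(3,4,5-trimethoxyphenyl)propanamide | CON(C)C(=O)[C@H](C)[C@@H](O[Si](CC)(CC)CC)c1cc(OC)c(OC)c(OC)c1 | intermediate
12 | [3,5-dimethoxy-4-(triisopropylsilyloxy)benzyl]magnesium chloride | COc1cc(C[Mg]Cl)cc(OC)c1O[Si](C(C)C)(C(C)C)C(C)C | intermediate (not isolated)
13 | chloromagnesium N-methoxy-N-methyl hemiaminal adduct of 11 and 12 (new carbon unspecified) | CON(C)C(O[Mg]Cl)(Cc1cc(OC)c(O[Si](C(C)C)(C(C)C)C(C)C)c(OC)c1)[C@H](C)[C@@H](O[Si](CC)(CC)CC)c1cc(OC)c(OC)c(OC)c1 | intermediate (not isolated)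
14 | (3R,4R)-1-[3,5-dimethoxy-4-(triisopropylsilyloxy)phenyl]-3-methyl-4-(triethylsilyloxy)-4-(3,4,5-trimethoxyphenyl)butan-2-one | O=C(Cc1cc(OC)c(O[Si](C(C)C)(C(C)C)C(C)C)c(OC)c1)[C@H](C)[C@@H](O[Si](CC)(CC)CC)c1cc(OC)c(OC)c(OC)c1 | intermediate
15 | (1R,2S)-3-[3,5-dimethoxy-4-(triisopropylsilyloxy)benzyl]-2-methyl-1-(3,4,5-trimethoxyphenyl)but-3-en-1-yl triethylsilyl ether | C=C(Cc1cc(OC)c(O[Si](C(C)C)(C(C)C)C(C)C)c(OC)c1)[C@H](C)[C@@H](O[Si](CC)(CC)CC)c1cc(OC)c(OC)c(OC)c1 | intermediate
16 | (1R,2S)-3-[3,5-dimethoxy-4-(triisopropylsilyloxy)benzyl]-2-methyl-1-(3,4,5-trimethoxyphenyl)but-3-en-1-ol | C=C(Cc1cc(OC)c(O[Si](C(C)C)(C(C)C)C(C)C)c(OC)c1)[C@H](C)[C@@H](O)c1cc(OC)c(OC)c(OC)c1 | intermediate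
17 | (1R,2S,3R)-4-[3,5-dimethoxy-4-(triisopropylsilyloxy)phenyl]-2,3-dimethyl-1-(3,4,5-trimethoxyphenyl)butan-1-ol | COc1cc(C[C@@H](C)[C@H](C)[C@@H](O)c2cc(OC)c(OC)c(OC)c2)cc(OC)c1O[Si](C(C)C)(C(C)C)C(C)C | intermediate
18 | (1R,2S,3R)-4-[3,5-dimethoxy-4-(triisopropylsilyloxy)phenyl]-2,3-dimethyl-1-(3,4,5-trimethoxyphenyl)butyl benzoate | COc1cc(C[C@@H](C)[C@H](C)[C@@H](OC(=O)c2ccccc2)c2cc(OC)c(OC)c(OC)c2)cc(OC)c1O[Si](C(C)C)(C(C)C)C(C)C | intermediate
19 | (1R,2S,3R)-4-(4-hydroxy-3,5-dimethoxyphenyl)-2,3-dimethyl-1-(3,4,5-trimethoxyphenyl)butyl benzoate | COc1cc(C[C@@H](C)[C@H](C)[C@@H](OC(=O)c2ccccc2)c2cc(OC)c(OC)c(OC)c2)cc(OC)c1O | intermediate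
20 | aryloxy(phenyl)(trifluoroacetoxy)-λ3-iodane of 19 | COc1cc(C[C@@H](C)[C@H](C)[C@@H](OC(=O)c2ccccc2)c2cc(OC)c(OC)c(OC)c2)cc(OC)c1O[I](OC(=O)C(F)(F)F)c1ccccc1 | intermediate (not isolated)
21 | (5R,6S,7R)-1,2,3,3',5'-pentamethoxy-6,7-dimethyl-4'-oxo-5,6,7,8-tetrahydrospiro[benzo[7]annulene-9,1'-cyclohexa[2,5]dien]-5-yl benzoate | COC1=CC2(C=C(OC)C1=O)C[C@@H](C)[C@H](C)[C@@H](OC(=O)c1ccccc1)c1cc(OC)c(OC)c(OC)c12 | target

**Step count and risks**

Total steps: 13. Longest linear sequence: 10 (steps 4–13; equally steps 1–3 followed by 7–13).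

Step 13 is the most likely to fail. The oxidised phenol may lose a benzylic proton to a p-quinone methide and close a six-membered ring, or be captured by solvent before the slower seven-ring closure, and the acid set free may trigger a dienone–phenol 1,2-shift of the product. The fallback replaces the cationic oxidation by a palladium-catalysed arylative dearomatisation under basic conditions; this reaction type is known for para-substituted phenols carrying a tethered aryl bromide, although a seven-membered closure would be an extension. It sets out from 17. Treatment with n-BuLi (2.2 equiv) and TMEDA in Et2O, −78 → 0 °C, should give alkoxide-directed ortho-lithiation between the carbinol carbon and the 3-methoxy group, forming the lithium alkoxide/aryllithium F1. Quenching with 1,2-dibromoethane should give (1R,2S,3R)-1-(2-bromo-3,4,5-trimethoxyphenyl)-4-[3,5-dimethoxy-4-(triisopropylsilyloxy)phenyl]-2,3-dimethylbutan-1-ol F2. Benzoylation as in step 11 gives the bromo benzoate F3, and TBAF/AcOH as in step 12 gives the bromo phenol F4. Pd2(dba)3, a bulky biaryl phosphine and K2CO3 in dioxane at 80–100 °C (oxidative addition, para-C palladation of the phenoxide, C–C reductive elimination) should then return to the route at 21.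

Step 10 is the second risk. The cationic rhodium catalyst may isomerise the exo-methylene into the trisubstituted styrene before reduction (for which the same model predicts the opposite C-3 configuration), or may be sequestered by the electron-rich arenes so that undirected, less face-selective reduction takes over. The fallback sets the same centre by substrate-controlled hydroboration and deoxygenation and starts from 15. 9-BBN in THF should add anti to the bulky silyloxy(aryl)methyl group with the C-2 hydrogen eclipsing the alkene, placing H on C-3 from the required face and giving the B-alkyl-9-BBN adduct F5. NaOH/H2O2 gives (2R,3S,4R)-2-[3,5-dimethoxy-4-(triisopropylsilyloxy)benzyl]-3-methyl-4-(triethylsilyloxy)-4-(3,4,5-trimethoxyphenyl)butan-1-ol F6. TsCl/pyridine gives its tosylate F7, and LiBHEt3 in THF reduces this to the triethylsilyl ether of 17 F8. PPTS/MeOH then returns to the route at 17.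

Step 7 is the third risk. Wurtz-type homocoupling during formation of the electron-rich benzylic Grignard reagent may leave too little nucleophile, and the excess reagent or warming needed to compensate may erode the α-centre. The fallback uses a thioester–organozinc (Fukuyama) ketone synthesis and starts from 9 and 4. Lithium ethanethiolate (EtSH, n-BuLi, THF, 0 °C) should cleave the imide to S-ethyl (2R,3R)-3-hydroxy-2-methyl-3-(3,4,5-trimethoxyphenyl)propanethioate F9, which TESCl/imidazole converts to its triethylsilyl ether F10. Zinc dust and LiCl in THF convert 4 to [3,5-dimethoxy-4-(triisopropylsilyloxy)benzyl]zinc chloride F11, which is far less prone to homocoupling. PdCl2(PPh3)2 (cat.) in toluene/THF at rt should couple F10 with F11 and return to the route at 14.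

**Further compounds**

F1 | step 13 | lithium alkoxide/C-2 aryllithium (dilithio species) of 17 | COc1cc(C[C@@H](C)[C@H](C)[C@@H](O[Li])c2cc(OC)c(OC)c(OC)c2[Li])cc(OC)c1O[Si](C(C)C)(C(C)C)C(C)C
F2 | step 13 | (1R,2S,3R)-1-(2-bromo-3,4,5-trimethoxyphenyl)-4-[3,5-dimethoxy-4-(triisopropylsilyloxy)phenyl]-2,3-dimethylbutan-1-ol | COc1cc(C[C@@H](C)[C@H](C)[C@@H](O)c2cc(OC)c(OC)c(OC)c2Br)cc(OC)c1O[Si](C(C)C)(C(C)C)C(C)C
F3 | step 13 | benzoate of F2 | COc1cc(C[C@@H](C)[C@H](C)[C@@H](OC(=O)c2ccccc2)c2cc(OC)c(OC)c(OC)c2Br)cc(OC)c1O[Si](C(C)C)(C(C)C)C(C)C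
F4 | step 13 | (1R,2S,3R)-1-(2-bromo-3,4,5-trimethoxyphenyl)-4-(4-hydroxy-3,5-dimethoxyphenyl)-2,3-dimethylbutyl benzoate | COc1cc(C[C@@H](C)[C@H](C)[C@@H](OC(=O)c2ccccc2)c2cc(OC)c(OC)c(OC)c2Br)cc(OC)c1O
F5 | step 10 | B-alkyl-9-borabicyclo[3.3.1]nonane adduct of 15 (boron on the former =CH2 carbon) | COc1cc(C[C@@H](CB2C3CCCC2CCC3)[C@H](C)[C@@H](O[Si](CC)(CC)CC)c2cc(OC)c(OC)c(OC)c2)cc(OC)c1O[Si](C(C)C)(C(C)C)C(C)C
F6 | step 10 | (2R,3S,4R)-2-[3,5-dimethoxy-4-(triisopropylsilyloxy)benzyl]-3-methyl-4-(triethylsilyloxy)-4-(3,4,5-trimethoxyphenyl)butan-1-ol | COc1cc(C[C@@H](CO)[C@H](C)[C@@H](O[Si](CC)(CC)CC)c2cc(OC)c(OC)c(OC)c2)cc(OC)c1O[Si](C(C)C)(C(C)C)C(C)C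
F7 | step 10 | 4-methylbenzenesulfonate of F6 | COc1cc(C[C@@H](COS(=O)(=O)c2ccc(C)cc2)[C@H](C)[C@@H](O[Si](CC)(CC)CC)c2cc(OC)c(OC)c(OC)c2)cc(OC)c1O[Si](C(C)C)(C(C)C)C(C)C
F8 | step 10 | triethylsilyl ether of 17 | COc1cc(C[C@@H](C)[C@H](C)[C@@H](O[Si](CC)(CC)CC)c2cc(OC)c(OC)c(OC)c2)cc(OC)c1O[Si](C(C)C)(C(C)C)C(C)C
F9 | step 7 | S-ethyl (2R,3R)-3-hydroxy-2-methyl-3-(3,4,5-trimethoxyphenyl)propanethioate | CCSC(=O)[C@H](C)[C@@H](O)c1cc(OC)c(OC)c(OC)c1
F10 | step 7 | S-ethyl (2R,3R)-2-methyl-3-(triethylsilyloxy)-3-(3,4,5-trimethoxyphenyl)propanethioate | CCSC(=O)[C@H](C)[C@@H](O[Si](CC)(CC)CC)c1cc(OC)c(OC)c(OC)c1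
F11 | step 7 | [3,5-dimethoxy-4-(triisopropylsilyloxy)benzyl]zinc chloride | COc1cc(C[Zn]Cl)cc(OC)c1O[Si](C(C)C)(C(C)C)C(C)C
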